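(The constants used here are those of an exercise; the rest is arithmetic.)

A leftover of starting material is the thing to look for in these flasks, although zeta holds one equivalent of partner and eta two.

- zeta: starting material 0.010 M; partner 10.0 mM; time 30 h
- eta: starting material 0.010 M; partner 20.0 mM; time 30 h

    starting material + partner → first product + released group (k1 = 7.06 L mol⁻¹ h⁻¹)
    partner + bis adduct → triple product + released group (k2 = 3.51 L mol⁻¹ h⁻¹)
    partner + first product → bis adduct + released group (k3 = 7.66 L mol⁻¹ h⁻¹)
    partner + triple product → tetra adduct + released group (k4 = 2.28 L mol⁻¹ h⁻¹)
    partner → decomposed reagent (k5 = 0.313 h⁻¹)

1. which of these there is most of at the end, counted by the starting material in it, zeta (triple product / starting material / first product / bis adduct)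
2. which of these there is most of at the end, counted by the starting material in it, eta (triple product / starting material / first product / bis adduct)
3. final amount of the leader among these, as a percentage of the starting material charged, in zeta
4. final amount of the leader among these, as a percentage of the starting material charged, in eta

Two numbers seem not to fit. In zeta, with the partner held as charged, the starting material has a half-life of 9.8 h, so 30 h spans 3.06 half-lives and looks ample. But the partner has a half-life of 2.2 h by decomposition, shorter than that of the starting material, and at the start of zeta it goes 4.4 times as fast to decomposed reagent as to first product.

The clock is therefore the wrong measure. With c(starting material) held at its charge, the partner falls in a pseudo-first-order way, with a loss constant of 0.384 h⁻¹ in both flasks. The useful quantity is the dose, 0.184 for zeta: the first-step rate constant times the charged c(partner), divided by that loss constant. The fraction of starting material surviving is the exponential of minus the dose, which gives 83.2% in zeta. In eta the dose is 0.368, which gives 69.2%. The time allowed is 13.6 partner half-lives, so in this reckoning nearly all of the dose is delivered within it. The reckoning overstates the partner's loss by holding c(starting material) at its charge, and understates it by leaving out the partner taken by the first product.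

The forecast, holding that the partner decomposes “much faster than it reacts”, names starting material in zeta at 83.2% and starting material in eta at 69.3%.

The flasks give starting material at 83.2% in zeta and starting material at 69.2% in eta, as the doses reckoned. In zeta, less of the partner's charge remains at the end, 0%, than of the starting material's, and the starting material still stands at 83.2% after 300 h. A neighbour of zeta charged with 0.040 M of starting material holds 0.250 equiv of partner. Its loss constant rises to 0.595 h⁻¹, its dose is 0.119, and the surviving fraction comes to 88.8%. That flask ends with 88.8% of its starting material and 10.5% as first product.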